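**Retrosynthetic overview**
1. 16 ⇒ benzaldehyde 14 + C3'-allylated acetophenone 13 (Claisen–Schmidt condensation, which also removes both acetates).
2. 13 ⇒ aryl allyl ether 11 (aromatic [3,3] shift; the C5–O stereocentre is converted into the C7 stereocentre).
3. 11 ⇒ phenol 10 + anti hydroxy ester 9. This C5–O(aryl) bond is the key disconnection and is made with retention under palladium catalysis.
4. 9 ⇒ aldol 7 (Evans–Tishchenko, sets C3) ⇒ cuelure 4 + enal 3 (boron aldol, sets C5) ⇒ 1 + 2 (Wittig).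
5. No ring is formed; all four benzene rings are bought.

Assumption: atom labels follow diarylheptanoid numbering (C1 = benzylic CH2 of the saturated arm, C3 = carbinol, C7 = diaryl methine). Primed numbers refer to ring A of the acetophenone/chalcone. Read this way, the target SMILES is (3R,5E,7S).

Step 1
Reactants: 1 4-acetoxybenzaldehyde; 2 (triphenylphosphoranylidene)acetaldehyde
Product: 3 (E)-3-(4-acetoxyphenyl)prop-2-enal
Conditions: toluene, 80 °C, 16 h
Reagents that add atoms: none
Why: Wittig olefination with a formyl-stabilised ylide is E-selective, leaves the aryl acetate alone and stops largely at the mono-homologated enal because 3 is less electrophilic than 1.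

Step 2
Reactants: 4 4-(4-acetoxyphenyl)butan-2-one (cuelure); 3 (E)-3-(4-acetoxyphenyl)prop-2-enal
Product: 7 (5S,6E)-1,7-bis(4-acetoxyphenyl)-5-hydroxyhept-6-en-3-one, via boron enolate 5 (not isolated), via boron aldolate 6 (not isolated)
Conditions: (+)-Ipc2BCl (1.3 equiv), Et3N (1.5 equiv), Et2O, 0 °C, 1 h; 3, −78 to −20 °C, 16 h; pH 7 buffer/MeOH
Reagents that add atoms: none
Why: Paterson-type boron aldol reaction in which the chloroborane/Et3N pair enolises the methyl ketone only on the CH3 side without touching the aryl acetates, and the isopinocampheyl ligands of the (+)-reagent direct attack to the enal face that gives the (5S)-carbinol (about 85:15 to 90:10 er expected for a methyl ketone, to be raised in step 3).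

Step 3
Reactants: 7 (5S,6E)-1,7-bis(4-acetoxyphenyl)-5-hydroxyhept-6-en-3-one; 8 4-chlorobenzaldehyde
Product: 9 (3R,5S,6E)-1,7-bis(4-acetoxyphenyl)-3-hydroxyhept-6-en-5-yl 4-chlorobenzoate
Conditions: SmI2 (0.3 equiv), 8 (4 equiv), THF, −10 °C, 4 h; recrystallise (EtOAc/heptane)
Reagents that add atoms: none
Why: Evans–Tishchenko reduction in which the aldehyde adds to the C5 hydroxyl and passes its hydride to the C3 ketone through a chair-like samarium chelate, which sets (3R) 1,3-anti to C5 (>20:1), leaves C3-OH free and converts the C5 oxygen into an allylic nucleofuge, a halobenzoate chosen for crystallinity so that recrystallisation can remove the minor enantiomer.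

Step 4
Reactants: 9 (3R,5S,6E)-1,7-bis(4-acetoxyphenyl)-3-hydroxyhept-6-en-5-yl 4-chlorobenzoate; 10 1-(2,4-dihydroxy-6-methoxyphenyl)ethanone
Product: 11 1-[4-{[(3R,5S,6E)-1,7-bis(4-acetoxyphenyl)-3-hydroxyhept-6-en-5-yl]oxy}-2-hydroxy-6-methoxyphenyl]ethanone
Conditions: Pd2(dba)3·CHCl3 (2.5 mol %), DPEphos (6 mol %), iPr2NEt (1.2 equiv), 10 (1.3 equiv), THF, 0 °C, 3 h
Reagents that add atoms: none
Why: Proposed new method: stereoretentive palladium-catalysed allylic aryloxylation of an unprotected Evans–Tishchenko hydroxy ester by a free polyphenol ketone, a substrate pairing on which this reactivity has not been shown; zerovalent palladium ionises only the allylic 4-chlorobenzoate anti to the leaving group, the resulting syn,syn 1-aryl-3-alkyl π-allyl complex cannot change faces by π-σ-π because both termini are substituted, and the amine-bound 4-OH of 10 (the only non-chelated and the most acidic OH) attacks anti to the metal at C5, the terminus that keeps the styrene conjugation and lies next to the hydrogen-bonding C3-OH, so two inversions give net retention (5S) with no protection of C3-OH, while low catalyst loading, a wide-bite-angle ligand and 0 °C limit palladium-palladium exchange and re-ionisation of 11; the closest known reaction type is the Tsuji–Trost O-allylation of simple phenols with allylic carbonates, which follows the same double inversion.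

Step 5
Reactants: 11 1-[4-{[(3R,5S,6E)-1,7-bis(4-acetoxyphenyl)-3-hydroxyhept-6-en-5-yl]oxy}-2-hydroxy-6-methoxyphenyl]ethanone
Product: 13 1-[3-{(3R,5E,7S)-1,7-bis(4-acetoxyphenyl)-3-hydroxyhept-5-en-7-yl}-2,4-dihydroxy-6-methoxyphenyl]ethanone, via ortho-dienone 12 (not isolated)
Conditions: Eu(fod)3 (10 mol %), toluene, 80 °C, 16 h
Reagents that add atoms: none
Why: Aromatic Claisen rearrangement under mild europium Lewis-acid catalysis, a concerted suprafacial [3,3] shift through a chair with the C4 chain equatorial that moves the aryl group from O-C5 to C7 on the same allyl face, so (5S,6E) becomes (7S,5E) while C3 is untouched, and the hydrogen-bonded 2'-OH/acetyl chelate localises C3'=C4' double-bond character so that the shift goes to C3' rather than C5', after which 12 enolises to the phenol.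

Step 6
Reactants: 13 1-[3-{(3R,5E,7S)-1,7-bis(4-acetoxyphenyl)-3-hydroxyhept-5-en-7-yl}-2,4-dihydroxy-6-methoxyphenyl]ethanone; 14 benzaldehyde
Product: 16 target, via deacetylated ketone 15 (not isolated)
Conditions: 14 (3 equiv), KOH (50 % aq), EtOH, rt, 48 h; 1 M HCl to pH 4, 0 °C
Reagents that add atoms: none
Why: Claisen–Schmidt condensation in which hydroxide first cleaves both aryl acetates to give 15, whose acetyl enolate adds to non-enolisable benzaldehyde and loses water by E1cB to the E-enone, while the polyphenolate form keeps the chalcone open and neither C3 nor the weakly acidic C7-H is affected at room temperature.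

**Compound list**
1 | 4-acetoxybenzaldehyde | CC(=O)Oc1ccc(C=O)cc1 | starting material
2 | (triphenylphosphoranylidene)acetaldehyde | O=CC=P(c1ccccc1)(c1ccccc1)c1ccccc1 | starting material
3 | (E)-3-(4-acetoxyphenyl)prop-2-enal | CC(=O)Oc1ccc(/C=C/C=O)cc1 | intermediate
4 | 4-(4-acetoxyphenyl)butan-2-one (cuelure) | CC(=O)CCc1ccc(OC(C)=O)cc1 | starting material
5 | 4-(4-acetoxyphenyl)but-1-en-2-yl diisopinocampheylborinate (boron enolate, not isolated) | C=C(CCc1ccc(OC(C)=O)cc1)OB([C@H]1C[C@H]2C[C@@H]([C@@H]1C)C2(C)C)[C@H]1C[C@H]2C[C@@H]([C@@H]1C)C2(C)C | intermediate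
6 | (5S)-O-diisopinocampheylboryl derivative of 7 (boron aldolate, not isolated) | CC(=O)Oc1ccc(CCC(=O)C[C@H](OB([C@H]2C[C@H]3C[C@@H]([C@@H]2C)C3(C)C)[C@H]2C[C@H]3C[C@@H]([C@@H]2C)C3(C)C)/C=C/c2ccc(OC(C)=O)cc2)cc1 | intermediate
7 | (5S,6E)-1,7-bis(4-acetoxyphenyl)-5-hydroxyhept-6-en-3-one | CC(=O)Oc1ccc(CCC(=O)C[C@H](O)/C=C/c2ccc(OC(C)=O)cc2)cc1 | intermediate
8 | 4-chlorobenzaldehyde | O=Cc1ccc(Cl)cc1 | starting material
9 | (3R,5S,6E)-1,7-bis(4-acetoxyphenyl)-3-hydroxyhept-6-en-5-yl 4-chlorobenzoate | CC(=O)Oc1ccc(CC[C@@H](O)C[C@H](OC(=O)c2ccc(Cl)cc2)/C=C/c2ccc(OC(C)=O)cc2)cc1 | intermediate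
10 | 1-(2,4-dihydroxy-6-methoxyphenyl)ethanone | CC(=O)c1c(O)cc(O)cc1OC | starting material
11 | 1-[4-{[(3R,5S,6E)-1,7-bis(4-acetoxyphenyl)-3-hydroxyhept-6-en-5-yl]oxy}-2-hydroxy-6-methoxyphenyl]ethanone | CC(=O)Oc1ccc(CC[C@@H](O)C[C@H](Oc2cc(O)c(C(C)=O)c(OC)c2)/C=C/c2ccc(OC(C)=O)cc2)cc1 | intermediate
12 | (3'R,7R,3R)-ortho-dienone, the keto tautomer of 13 with sp3 C3' (not isolated) | CC(=O)C1=C(O)[C@@H]([C@@H](/C=C/C[C@H](O)CCc2ccc(OC(C)=O)cc2)c2ccc(OC(C)=O)cc2)C(=O)C=C1OC | intermediate
13 | 1-[3-{(3R,5E,7S)-1,7-bis(4-acetoxyphenyl)-3-hydroxyhept-5-en-7-yl}-2,4-dihydroxy-6-methoxyphenyl]ethanone | COc1cc(O)c([C@@H](/C=C/C[C@H](O)CCc2ccc(OC(C)=O)cc2)c2ccc(OC(C)=O)cc2)c(O)c1C(C)=O | intermediate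
14 | benzaldehyde | O=Cc1ccccc1 | starting material
15 | 1-[3-{(3R,5E,7S)-3-hydroxy-1,7-bis(4-hydroxyphenyl)hept-5-en-7-yl}-2,4-dihydroxy-6-methoxyphenyl]ethanone (not isolated) | COc1cc(O)c([C@@H](/C=C/C[C@H](O)CCc2ccc(O)cc2)c2ccc(O)cc2)c(O)c1C(C)=O | intermediate
16 | target, (3R,5E,7S) | COc1cc(O)c([C@@H](/C=C/C[C@H](O)CCc2ccc(O)cc2)c2ccc(O)cc2)c(O)c1C(=O)/C=C/c1ccccc1 | target

**Totals**
Total step count: 6.
Longest linear sequence: 6 (1 → 3 → 7 → 9 → 11 → 13 → 16).

**The three steps most likely to fail**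

**Step 4 (the proposed new step).**
- Risks: loss of er through palladium-palladium exchange or re-ionisation of 11, attack at C7, and closure of C3-OH onto the allyl unit.
- The fallback uses known chemistry with the opposite stereochemical logic (SN2 inversion instead of double inversion). It sets out from 3 and 4 and comes back at 11.
- The aldol of step 2 is run with (−)-Ipc2BCl to give (5R,6E)-1,7-bis(4-acetoxyphenyl)-5-hydroxyhept-6-en-3-one F1.
- Narasaka–Prasad reduction (Et2BOMe, NaBH4, THF/MeOH, −78 °C) then gives the syn diol (3R,5R,6E)-1,7-bis(4-acetoxyphenyl)hept-6-ene-3,5-diol F2.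
- A Mitsunobu etherification with 10 (PPh3, DIAD, toluene, 0 °C) displaces the more reactive allylic C5-OH with inversion and delivers 11.

**Step 5.**
- Risks: some migration to C5', or partial ionisation that lowers the chirality transfer.
- The fallback moves the anchoring oxygen from O-4' to O-2', so that only one ortho carbon is free. It sets out from 9 and 10 and comes back at 15 in the flask of step 6.
- Compound 10 is acetylated at its non-chelated hydroxyl (Ac2O 1.0 equiv, pyridine, 0 °C) to give 4-acetyl-3-hydroxy-5-methoxyphenyl acetate F3.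
- F3 is O-allylated with 9 by the palladium protocol of step 4, with Cs2CO3 as base. This gives 1-[2-{[(3R,5S,6E)-1,7-bis(4-acetoxyphenyl)-3-hydroxyhept-6-en-5-yl]oxy}-4-acetoxy-6-methoxyphenyl]ethanone F4.
- The Claisen rearrangement of F4 (Eu(fod)3, toluene, 80 °C, or N,N-diethylaniline, 150 °C) can end only at C3'. It gives 1-[3-{(3R,5E,7S)-1,7-bis(4-acetoxyphenyl)-3-hydroxyhept-5-en-7-yl}-4-acetoxy-2-hydroxy-6-methoxyphenyl]ethanone F5.
- The KOH of step 6 strips all three acetates of F5 to give 15.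

**Step 2.**
- Risk: boron aldol reactions of methyl ketones give only moderate er, and the upgrade at 9 depends on that ester crystallising well.
- The fallback replaces reagent control by catalytic Lewis-base control. It sets out from 3, with commercial 4-(4-hydroxyphenyl)butan-2-one in place of 4, and comes back at 7.
- The hydroxy ketone is treated with LiN(iPr)2 (2.2 equiv) and Me3SiCl (THF, −78 °C) to give 2-(trimethylsilyloxy)-4-[4-(trimethylsilyloxy)phenyl]but-1-ene F6.
- F6 adds to 3 in a Mukaiyama aldol reaction promoted by SiCl4 and 5 mol % of a binaphthyl-2,2'-diamine-derived bisphosphoramide (the antipode that gives the 5S carbinol; CH2Cl2, −78 °C). Enals typically give above 95:5 er under these conditions.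
- Work-up with aqueous KF/NaHCO3 gives (5S,6E)-7-(4-acetoxyphenyl)-5-hydroxy-1-(4-hydroxyphenyl)hept-6-en-3-one F7.
- Ac2O (1.05 equiv) with NaHCO3 acetylates only the phenol of F7 and returns 7.

**Further compounds**
F1 | step 4 | (5R,6E)-1,7-bis(4-acetoxyphenyl)-5-hydroxyhept-6-en-3-one | CC(=O)Oc1ccc(CCC(=O)C[C@@H](O)/C=C/c2ccc(OC(C)=O)cc2)cc1
F2 | step 4 | (3R,5R,6E)-1,7-bis(4-acetoxyphenyl)hept-6-ene-3,5-diol | CC(=O)Oc1ccc(CC[C@@H](O)C[C@@H](O)/C=C/c2ccc(OC(C)=O)cc2)cc1
F3 | step 5 | 4-acetyl-3-hydroxy-5-methoxyphenyl acetate | CC(=O)Oc1cc(O)c(C(C)=O)c(OC)c1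
F4 | step 5 | 1-[2-{[(3R,5S,6E)-1,7-bis(4-acetoxyphenyl)-3-hydroxyhept-6-en-5-yl]oxy}-4-acetoxy-6-methoxyphenyl]ethanone | CC(=O)Oc1ccc(CC[C@@H](O)C[C@H](Oc2cc(OC(C)=O)cc(OC)c2C(C)=O)/C=C/c2ccc(OC(C)=O)cc2)cc1
F5 | step 5 | 1-[3-{(3R,5E,7S)-1,7-bis(4-acetoxyphenyl)-3-hydroxyhept-5-en-7-yl}-4-acetoxy-2-hydroxy-6-methoxyphenyl]ethanone | COc1cc(OC(C)=O)c([C@@H](/C=C/C[C@H](O)CCc2ccc(OC(C)=O)cc2)c2ccc(OC(C)=O)cc2)c(O)c1C(C)=O
F6 | step 2 | 2-(trimethylsilyloxy)-4-[4-(trimethylsilyloxy)phenyl]but-1-ene | C=C(CCc1ccc(O[Si](C)(C)C)cc1)O[Si](C)(C)C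
F7 | step 2 | (5S,6E)-7-(4-acetoxyphenyl)-5-hydroxy-1-(4-hydroxyphenyl)hept-6-en-3-one | O=C(CCc1ccc(O)cc1)C[C@H](O)/C=C/c1ccc(OC(C)=O)cc1
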